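**Retrosynthetic overview**
- The target is (2S)-4'-O-geranylnaringenin. Ring C is opened at O1–C2 and at C4–C4a, which leads back to an achiral isomer of the target, the 3,5-dihydroxyphenyl ester of (E)-4-geranyloxycinnamic acid, in which the two halves are tethered through the ester (O–acyl) bond.
- Forward, in one pot: a photo-Fries 1,3-acyl shift makes C4–C4a and gives the 2',4',6'-trihydroxychalcone; a chiral bifunctional base then closes it by a biomimetic (chalcone-isomerase-like) oxa-Michael addition that makes O1–C2, ring C and the C2 stereocentre. Rings A and B are bought; ring C is the only ring formed.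
- Enabling feature: the C3-symmetric 1,3,5-trioxygenated ring A. Each ring CH (C2, C4, C6 of the phloroglucinol ester) lies between two oxygens, so every possible acyl migration terminus gives the same 2-acylphloroglucinol. That product always has an ortho OH to become O1 and a second one left as the chelated 5-OH.
- The ester comes from phloroglucinol and (E)-4-geranyloxycinnamic acid (Steglich); the acid comes from 4-hydroxybenzaldehyde by O-geranylation and Knoevenagel–Doebner condensation. The geranyl ether is installed first, so no phenol has to be differentiated on the flavanone and every later step is acid-free.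

Key step: step 4

Of the quinine- and quinidine-derived thioureas, the one that gives the 2S series (Si-face attack at C-β) is used in step 4; both are commercially available.

**Step 1**
Reactants: 1 4-hydroxybenzaldehyde; 2 geranyl bromide [(2E)-1-bromo-3,7-dimethylocta-2,6-diene]
Product: 3 4-(geranyloxy)benzaldehyde
Conditions: K2CO3, acetone, reflux
Reagents that add atoms: none
Why: Williamson ether synthesis, in which the phenoxide displaces the primary allylic bromide by SN2 without allylic transposition, so the E-alkene of the geranyl unit is retained.

**Step 2**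
Reactants: 3 4-(geranyloxy)benzaldehyde; 4 malonic acid
Product: 5 (E)-3-[4-(geranyloxy)phenyl]prop-2-enoic acid
Conditions: pyridine, piperidine (cat.), 90 °C; then cold aq. citric acid
Reagents that add atoms: none
Why: Knoevenagel–Doebner condensation with decarboxylation should give the E-cinnamic acid selectively, and the basic medium leaves the allylic aryl ether untouched.

**Step 3**
Reactants: 5 (E)-3-[4-(geranyloxy)phenyl]prop-2-enoic acid; 6 phloroglucinol (benzene-1,3,5-triol, anhydrous, 4 equiv)
Product: 7 3,5-dihydroxyphenyl (E)-3-[4-(geranyloxy)phenyl]prop-2-enoate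
Conditions: DCC, DMAP (cat.), THF, 0 °C → rt
Reagents that add atoms: none
Why: Steglich esterification under neutral conditions, in which the excess of the cheap, water-extractable triol should favour the mono-ester statistically.

**Step 4**
Reactants: 7 3,5-dihydroxyphenyl (E)-3-[4-(geranyloxy)phenyl]prop-2-enoate
Product: 9 (2S)-4'-O-geranylnaringenin, via trihydroxychalcone 8 (not isolated)
Conditions: hν (300 nm), Ar-sparged PhCl (5 mM), 20 °C; then lamp off, [3,5-bis(trifluoromethyl)phenyl]thiourea of 9-amino-9-deoxy-epi-quinine or 9-amino-9-deoxy-epi-quinidine (10 mol %, the pseudoenantiomer that furnishes 9), −20 → 0 °C, dark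
Reagents that add atoms: none
Why: Excitation of the aryl cinnamate homolyses the ArO–C(=O) bond to a caged 3,5-dihydroxyphenoxyl/cinnamoyl radical pair, which recombines at a ring carbon and tautomerises to acylphloroglucinol 8 (C4–C4a bond), and in the dark the bifunctional base then adds a 2'-phenoxide of 8 to C-β (O1–C2 bond), the isomerisation that chalcone isomerase carries out in the biosynthesis. The closest known reaction types are the photo-Fries rearrangement of hydroxyphenyl cinnamates to 2'-hydroxychalcones and the cinchona-base-catalysed asymmetric oxa-Michael cyclisation of 2'-hydroxychalcones that carry a second ortho hydroxyl. The dihydropyranone ring (ring C) closes in the 6-endo-trig mode. C2, the only stereocentre, is set under catalyst control: the quinuclidinium–phenoxide ion pair and the thiourea hydrogen-bonded to the enone carbonyl should direct oxygen to the Si face of C-β of the E-enone, which corresponds to 2S. The acyl shift needs no regiocontrol because C2, C4 and C6 of the 1,3,5-trioxygenated ring all give the same 2-acylphloroglucinol, and either of its two equivalent ortho hydroxyls can close the ring while the other remains as the chelated 5-OH. The geranyl ether and its two trisubstituted alkenes should survive because the medium is neutral, acid-free and oxygen-free, and telescoping avoids the uncontrolled racemic closure that isolation of 8 would invite.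

**Compound list**
1 | 4-hydroxybenzaldehyde | O=Cc1ccc(O)cc1 | starting material
2 | geranyl bromide, (2E)-1-bromo-3,7-dimethylocta-2,6-diene | CC(C)=CCC/C(C)=C/CBr | starting material
3 | 4-(geranyloxy)benzaldehyde | CC(C)=CCC/C(C)=C/COc1ccc(C=O)cc1 | intermediate
4 | malonic acid | OC(=O)CC(=O)O | starting material
5 | (E)-3-[4-(geranyloxy)phenyl]prop-2-enoic acid | CC(C)=CCC/C(C)=C/COc1ccc(/C=C/C(=O)O)cc1 | intermediate
6 | phloroglucinol (benzene-1,3,5-triol) | Oc1cc(O)cc(O)c1 | starting material
7 | 3,5-dihydroxyphenyl (E)-3-[4-(geranyloxy)phenyl]prop-2-enoate | CC(C)=CCC/C(C)=C/COc1ccc(/C=C/C(=O)Oc2cc(O)cc(O)c2)cc1 | intermediate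
8 | (E)-3-[4-(geranyloxy)phenyl]-1-(2,4,6-trihydroxyphenyl)prop-2-en-1-one (trihydroxychalcone, not isolated) | CC(C)=CCC/C(C)=C/COc1ccc(/C=C/C(=O)c2c(O)cc(O)cc2O)cc1 | intermediate
9 | (2S)-5,7-dihydroxy-2-[4-(geranyloxy)phenyl]chroman-4-one, (2S)-4'-O-geranylnaringenin | CC(C)=CCC/C(C)=C/COc1ccc([C@@H]2CC(=O)c3c(O)cc(O)cc3O2)cc1 | target

Total step count: 4
Longest linear sequence: 4 steps (1 → 3 → 5 → 7 → 9)

**Steps most likely to fail**

Step 4. Two processes may fail. The photochemical acyl shift may be outrun by E/Z isomerisation of the 4-alkoxycinnamoyl chromophore, by [2+2] dimerisation or by escape of the radical pair from the solvent cage. The ring closure may proceed with poor facial selectivity, be overtaken by uncatalysed closure (also of Z-chalcone), or be eroded by retro-oxa-Michael opening of the product. The fallback gives up the acyl shift and forms the C2–aryl bond by asymmetric conjugate arylation, a known way to enantioenriched flavanones. It sets out from geranyl bromide 2, which O-alkylates commercial 4-hydroxyphenylboronic acid pinacol ester (K2CO3, DMF, rt) to give 4-(geranyloxy)phenylboronic acid pinacol ester F1. Commercial 5,7-dihydroxychromone is protected (MOMCl, NaH, DMF) as 5,7-bis(methoxymethoxy)-4H-chromen-4-one F2. Rh(I)-catalysed asymmetric 1,4-addition of F1 to F2 (Rh(I) precursor, atropisomeric bisphosphine of the antipode that gives 2S, aq. KOH, toluene, 50 °C) should give (2S)-2-[4-(geranyloxy)phenyl]-5,7-bis(methoxymethoxy)chroman-4-one F3. Removal of the MOM groups (dilute HCl, MeOH, ≤40 °C) comes back to the route at 9.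

Step 3. Acylation may run on to di- and tri-esters, and the nucleophilic ring carbon of phloroglucinol may add in conjugate fashion to the unsaturated acylpyridinium intermediate. The fallback desymmetrises the triol before the acid is committed. It sets out from phloroglucinol 6, which is silylated (TBSCl 2 equiv, imidazole, DMF; the separable mono- and tris-silyl ethers are recycled) to 3,5-bis(tert-butyldimethylsilyloxy)phenol F4. Steglich coupling of F4 with acid 5 (1:1, DCC, DMAP cat., CH2Cl2) should give 3,5-bis(tert-butyldimethylsilyloxy)phenyl (E)-3-[4-(geranyloxy)phenyl]prop-2-enoate F5. Desilylation with HF·pyridine in THF at 0 °C, which spares the aryl ester and the geranyl ether, comes back to the route at 7.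

Step 2. Condensation and decarboxylation may stay incomplete, or the allylic aryl ether may be partly cleaved or isomerised during prolonged heating and acidic work-up. The fallback buys the cinnamate double bond instead of making it. It sets out from geranyl bromide 2, which alkylates commercial methyl (E)-4-hydroxycinnamate (K2CO3, acetone, reflux) to methyl (E)-3-[4-(geranyloxy)phenyl]prop-2-enoate F6. Saponification (LiOH, THF/MeOH/H2O, rt; cold citric acid work-up) comes back to the route at 5.

**Further compounds**
F1 | step 4 | 4-(geranyloxy)phenylboronic acid pinacol ester | CC(C)=CCC/C(C)=C/COc1ccc(B2OC(C)(C)C(C)(C)O2)cc1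
F2 | step 4 | 5,7-bis(methoxymethoxy)-4H-chromen-4-one | O=c1ccoc2cc(OCOC)cc(OCOC)c12
F3 | step 4 | (2S)-2-[4-(geranyloxy)phenyl]-5,7-bis(methoxymethoxy)chroman-4-one | CC(C)=CCC/C(C)=C/COc1ccc([C@@H]2CC(=O)c3c(OCOC)cc(OCOC)cc3O2)cc1
F4 | step 3 | 3,5-bis(tert-butyldimethylsilyloxy)phenol | CC(C)(C)[Si](C)(C)Oc1cc(O)cc(O[Si](C)(C)C(C)(C)C)c1
F5 | step 3 | 3,5-bis(tert-butyldimethylsilyloxy)phenyl (E)-3-[4-(geranyloxy)phenyl]prop-2-enoate | CC(C)=CCC/C(C)=C/COc1ccc(/C=C/C(=O)Oc2cc(O[Si](C)(C)C(C)(C)C)cc(O[Si](C)(C)C(C)(C)C)c2)cc1
F6 | step 2 | methyl (E)-3-[4-(geranyloxy)phenyl]prop-2-enoate | CC(C)=CCC/C(C)=C/COc1ccc(/C=C/C(=O)OC)cc1
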